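**Plan**

1. Retrosynthesis (decalin numbering of the target: C1 ester, C2 OH, C3 oxiranyl, C4 CH2, C4a/C5 methyls, C7 ketone): open the oxirane C–O bond to a tertiary alcohol/primary tosylate, take C2–OH back to a ketone, then cut ring bond C3–C4 and rejoin C4 to C2 (retro-semipinacol) to reach a cis-hydrindane cyclopentanol carrying a 2,3-epoxy-alcohol side chain.
2. Further cuts: epoxide O (Sharpless epoxidation of a Z-allylic alcohol), ester C–O, C1–H (ketone reduction), C2–O (enolate hydroxylation), C2–alkenyl (Pd enolate coupling), C5–CH3 (cuprate), the cyclopentanone C–C bond (Stetter) and the allyl–C4a bond (dearomatization of p-cresol).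
3. Forward order: ring A from p-cresol as a prochiral dienone, then the cyclopentanone by Stetter reaction, then side chain and both oxygens on the five-membered ring, then ring B by one-carbon ring expansion, then C2 reduction, and the oxirane last.
4. Enabling feature: in ring B the oxygen on C2 and the oxygen-bearing quaternary carbon on the neighbouring ring atom C3 form an O–C2–C3–C–O (β-hydroxy ketone) pattern. C3 can therefore be the oxirane CH of a 1-(oxiranyl)cyclopentanol and be inserted between C2 and C4 by a 2,3-epoxy-alcohol semipinacol shift.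
5. Stereochemistry: C4a/C8a from the catalyst in the desymmetrizing Stetter step; C5 from cuprate addition anti to the cyclopentane; C1 from hydride attack anti to the alkenyl group, after face-selective hydroxylation of the neighbouring carbon; C3 and the oxirane carbon from the Sharpless epoxidation, carried over by anti migration and retention; C2 from directed axial hydride delivery.

Key step: step 13

Assumption: the enantiomer of the aminoindanol-derived triazolium precatalyst that gives (3aR,7aS)-5 is used (both are catalogue items), and (2E)-3-methylpent-2-enoic acid is taken as a catalogue compound.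

**Route**

Step 1
Reactants: 1 p-cresol; 2 allyltrimethylsilane
Product: 3 4-allyl-4-methylcyclohexa-2,5-dien-1-one
Conditions: PhI(OAc)2 (1.1 equiv), (CF3)2CHOH, 0 °C
Reagents that add atoms: none
Why: Oxidative dearomatization: the iodine(III)-generated phenoxenium ion is trapped at the methyl-bearing para carbon by the allylsilane (dearomative Hosomi–Sakurai-type allylation), giving the prochiral 4,4-disubstituted dienone without a stereocentre.

Step 2
Reactants: 3 4-allyl-4-methylcyclohexa-2,5-dien-1-one
Product: 4 3-(1-methyl-4-oxocyclohexa-2,5-dien-1-yl)propanal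
Conditions: PdCl2(PhCN)2 (10 mol%), CuCl2·2H2O (10 mol%), AgNO2 (5 mol%), t-BuOH/MeNO2, O2 (1 atm), rt
Reagents that add atoms: dioxygen, O=O
Why: The nitrite-modified (aldehyde-selective) Wacker oxidation should place oxygen on the terminal carbon of the unbiased allyl group, while the electron-poor dienone alkenes stay untouched.

Step 3
Reactants: 4 3-(1-methyl-4-oxocyclohexa-2,5-dien-1-yl)propanal
Product: 5 (3aR,7aS)-3a-methyl-2,3,3a,7a-tetrahydro-1H-indene-1,6(7H)-dione (cis-fused)
Conditions: aminoindanol-derived N-C6F5 triazolium tetrafluoroborate (10 mol%), KHMDS (10 mol%), toluene, rt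
Reagents that add atoms: none
Why: Desymmetrizing intramolecular Stetter reaction: the Breslow intermediate adds 5-exo-trig to one of the two enantiotopic enone β-carbons, so the chiral carbene fixes the quaternary carbon and the adjacent ring-fusion CH, which are cis because of the tether.

Step 4
Reactants: 5 (3aR,7aS)-3a-methyl-2,3,3a,7a-tetrahydro-1H-indene-1,6(7H)-dione
Product: 7 (3aR,4S,7aS)-3a,4-dimethyl-6-[(triisopropylsilyl)oxy]-2,3,3a,4,7,7a-hexahydro-1H-inden-1-one, via lithium enolate 6 (not isolated)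
Conditions: Me2CuLi, Et2O, −78 °C; then TIPSOTf, −78 → 0 °C
Reagents that add atoms: lithium dimethylcuprate, [Li+].C[Cu-]C; triisopropylsilyl trifluoromethanesulfonate, CC(C)[Si](C(C)C)(C(C)C)OS(=O)(=O)C(F)(F)F
Why: Cuprate conjugate addition to the cyclohexenone should occur anti to the pseudo-axial cyclopentane CH2 (open face of the cis-hydrindenone), placing the new methyl cis to the angular methyl; O-silylation of the regiodefined enolate masks the six-ring ketone as a TIPS enol ether until step 11.

Step 5
Reactants: 8 prop-2-yn-1-ol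
Product: 10 (Z)-3-iodo-2-methylprop-2-en-1-ol, via alkenylmagnesium alkoxide 9 (not isolated)
Conditions: MeMgBr (2.3 equiv), CuI (10 mol%), Et2O, −10 °C → rt; then I2, −10 °C
Reagents that add atoms: methylmagnesium bromide, C[Mg]Br; iodine, II
Why: Copper-catalysed anti-carbomagnesiation of the propargylic alkoxide gives the chelated alkenylmagnesium with Mg cis to CH2O, and iodinolysis with retention gives the Z iodide.

Step 6
Reactants: 10 (Z)-3-iodo-2-methylprop-2-en-1-ol
Product: 11 (Z)-tert-butyl[(3-iodo-2-methylprop-2-en-1-yl)oxy]dimethylsilane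
Conditions: TBSCl, imidazole, CH2Cl2, 0 °C → rt
Reagents that add atoms: tert-butyldimethylsilyl chloride, CC(C)(C)[Si](C)(C)Cl
Why: Standard silylation of the primary alcohol so that the iodide can be used in the enolate coupling.

Step 7
Reactants: 7 (3aR,4S,7aS)-3a,4-dimethyl-6-[(triisopropylsilyl)oxy]-2,3,3a,4,7,7a-hexahydro-1H-inden-1-one; 11 (Z)-tert-butyl[(3-iodo-2-methylprop-2-en-1-yl)oxy]dimethylsilane
Product: 12 (3aR,4S,7aS)-2-[(1Z)-3-{[tert-butyl(dimethyl)silyl]oxy}-2-methylprop-1-en-1-yl]-3a,4-dimethyl-6-[(triisopropylsilyl)oxy]-2,3,3a,4,7,7a-hexahydro-1H-inden-1-one (mixture at C2)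
Conditions: Pd2(dba)3 (2.5 mol%), Q-Phos (5 mol%), LiHMDS (2.2 equiv), THF, rt → 50 °C
Reagents that add atoms: none
Why: Palladium-catalysed α-alkenylation of a ketone enolate (Buchwald–Hartwig-type enolate coupling) at the CH2 rather than the hindered ring-fusion CH, with retention of the Z geometry; excess base keeps the product as its dienolate, and the new C2 centre is uncontrolled because it is planarised in step 8.

Step 8
Reactants: 12 the alkenylated ketone
Product: 14 (2R,3aR,4S,7aS)-2-hydroxy-2-[(1Z)-3-{[tert-butyl(dimethyl)silyl]oxy}-2-methylprop-1-en-1-yl]-3a,4-dimethyl-6-[(triisopropylsilyl)oxy]-2,3,3a,4,7,7a-hexahydro-1H-inden-1-one, via potassium dienolate 13 (not isolated)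
Conditions: KHMDS (1.2 equiv), THF, −78 °C; then 2-(phenylsulfonyl)-3-phenyloxaziridine, −78 °C
Reagents that add atoms: 2-(phenylsulfonyl)-3-phenyloxaziridine, O=S(=O)(c1ccccc1)N1OC1c1ccccc1
Why: Davis α-hydroxylation of the dienolate at the α-carbon; oxygen should enter from the open face of the cyclopentane envelope (the face of 7a-H and the angular methyl, away from the six-membered ring), which sets C2 with the alkenyl group on the face of the six-membered ring.

Step 9
Reactants: 14 the α-hydroxy ketone
Product: 15 (1S,2R,3aR,4S,7aS)-2-[(1Z)-3-{[tert-butyl(dimethyl)silyl]oxy}-2-methylprop-1-en-1-yl]-3a,4-dimethyl-6-[(triisopropylsilyl)oxy]-2,3,3a,4,7,7a-hexahydro-1H-indene-1,2-diol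
Conditions: NaBH4, MeOH/THF, −20 °C
Reagents that add atoms: none
Why: Hydride should attack the C1 carbonyl from the open face, anti to the C2 alkenyl group and to the ring-A CH2 on C7a, giving the 1,2-trans diol with the C1 oxygen on the face required for the ester carbon of the target.

Step 10
Reactants: 15 the diol; 16 (2E)-3-methylpent-2-enoic acid
Product: 17 (1S,2R,3aR,4S,7aS)-2-hydroxy-2-[(1Z)-3-{[tert-butyl(dimethyl)silyl]oxy}-2-methylprop-1-en-1-yl]-3a,4-dimethyl-6-[(triisopropylsilyl)oxy]-2,3,3a,4,7,7a-hexahydro-1H-inden-1-yl (2E)-3-methylpent-2-enoate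
Conditions: EDC·HCl, DMAP, CH2Cl2, 0 °C → rt
Reagents that add atoms: none
Why: Steglich esterification of the only acylable (secondary) hydroxyl; the tertiary alcohol is inert, and the ester is in place before any second secondary hydroxyl exists.

Step 11
Reactants: 17 the silylated ester
Product: 18 (1S,2R,3aR,4S,7aS)-2-hydroxy-2-[(1Z)-3-hydroxy-2-methylprop-1-en-1-yl]-3a,4-dimethyl-6-oxooctahydro-1H-inden-1-yl (2E)-3-methylpent-2-enoate
Conditions: TBAF, AcOH, THF, 0 °C → rt
Reagents that add atoms: none
Why: Buffered fluoride cleaves the primary TBS ether and the TIPS enol ether (C-protonation returns the six-ring ketone) without touching the ester; the trans relation of ester and tertiary OH disfavours acyl migration.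

Step 12
Reactants: 18 the Z-ene-diol keto ester
Product: 20 (1S,2S,3aR,4S,7aS)-2-hydroxy-3a,4-dimethyl-2-[(2R,3S)-3-methyl-3-{[(4-methylphenyl)sulfonyl]oxymethyl}oxiran-2-yl]-6-oxooctahydro-1H-inden-1-yl (2E)-3-methylpent-2-enoate, via epoxy alcohol 19 (not isolated)
Conditions: Ti(OiPr)4 (0.5 equiv), L-(+)-DET (0.6 equiv), TBHP, 4 Å MS, CH2Cl2, −20 °C; then TsCl, Et3N, DMAP (cat.), −10 °C
Reagents that add atoms: tert-butyl hydroperoxide, CC(C)(C)OO; p-toluenesulfonyl chloride, Cc1ccc(cc1)S(=O)(=O)Cl
Why: Sharpless asymmetric epoxidation of the primary Z-allylic alcohol: L-(+)-DET should deliver oxygen to the face that gives the (2R,3S)-oxirane, the same face the A(1,3)-minimised conformer of the substrate exposes, and the epoxy alcohol is tosylated in situ at the primary hydroxyl only.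

Step 13
Reactants: 20 the epoxy tosylate
Product: 21 (1S,3R,4aR,5S,8aS)-3-[(2R)-2-hydroxy-1-{[(4-methylphenyl)sulfonyl]oxy}propan-2-yl]-4a,5-dimethyl-2,7-dioxodecahydronaphthalen-1-yl (2E)-3-methylpent-2-enoate
Conditions: BF3·OEt2 (0.5 equiv), CH2Cl2, −78 → −30 °C
Reagents that add atoms: none
Why: BF3 coordinates the oxirane oxygen and, as the bond from oxygen to the oxirane CH (the carbon attached to carbinol C2 of the indane) breaks, the ring bond C2–C3 (the CH2 next to the angular-methyl carbon) migrates to that carbon anti-periplanar to the leaving oxygen while C2 becomes the ketone, a type-3 semipinacol rearrangement of a 2,3-epoxy tertiary alcohol. The closest known reaction type is the Lewis-acid ring expansion of 1-(oxiran-2-yl)cycloalkanols to 2-(1-hydroxyalkyl)cycloalkanones. No ring is closed by an exo or endo attack: the cyclohexanone (ring B) arises from the cyclopentanol by enlargement, the oxirane CH being inserted between C2 and C3 through the 1,2-shift. The new ring stereocentre (C3 of the decalin) forms with inversion at the oxirane CH and is therefore fixed by the epoxide configuration from step 12, and the tertiary carbinol of the side chain keeps its C–O bond and configuration. The step needs cleavage at the oxirane CH and not at the tertiary carbon, which the β-tosyloxy group (it destabilises positive charge there) and the push of the adjacent carbinol should secure, and it needs migration of the CH2 and not of the ester-bearing CH, which the acyloxy group disfavours electronically. With the C2 configuration from step 8, the rotamer that places the CH2 anti to the C–O bond also keeps the bulky oxirane carbon next to OH and not between the two ring carbons, and the same rotamer holds the ester carbonyl away from the backside of the oxirane CH.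

Step 14
Reactants: 21 the ring-expanded β-hydroxy ketone
Product: 22 (1S,2R,3S,4aR,5S,8aS)-2-hydroxy-3-[(2R)-2-hydroxy-1-{[(4-methylphenyl)sulfonyl]oxy}propan-2-yl]-4a,5-dimethyl-7-oxodecahydronaphthalen-1-yl (2E)-3-methylpent-2-enoate
Conditions: Me4NBH(OAc)3, MeCN/AcOH, −30 °C
Reagents that add atoms: none
Why: Evans–Saksena reduction: the tertiary β-hydroxyl binds boron and delivers hydride only to the β-hydroxy ketone (the isolated C7 ketone is not reduced), along the axial trajectory anti to the axial acyloxy group, which should give the equatorial C2 alcohol cis to the ester.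

Step 15
Reactants: 22 the hydroxy tosylate
Product: 23 (1S,2R,3S,4aR,5S,8aS)-2-hydroxy-4a,5-dimethyl-3-[(2R)-2-methyloxiran-2-yl]-7-oxodecahydronaphthalen-1-yl (2E)-3-methylpent-2-enoate (CNP0103173.1)
Conditions: t-BuOK (1.05 equiv), THF, −78 → −40 °C
Reagents that add atoms: none
Why: Williamson 3-exo-tet closure of the tertiary alkoxide onto the primary tosylate forms the oxirane with retention at the quaternary carbon; one equivalent of base at low temperature is chosen to keep O→O acyl migration slow.

**Compound list**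

1 | p-cresol | Cc1ccc(O)cc1 | starting material
2 | allyltrimethylsilane | C=CC[Si](C)(C)C | starting material
3 | 4-allyl-4-methylcyclohexa-2,5-dien-1-one | C=CCC1(C)C=CC(=O)C=C1 | intermediate
4 | 3-(1-methyl-4-oxocyclohexa-2,5-dien-1-yl)propanal | O=CCCC1(C)C=CC(=O)C=C1 | intermediate
5 | (3aR,7aS)-3a-methyl-2,3,3a,7a-tetrahydro-1H-indene-1,6(7H)-dione | C[C@]12CCC(=O)[C@H]1CC(=O)C=C2 | intermediate
6 | lithium enolate of the 4-methylated dione (O-Li at C6) | C[C@]12CCC(=O)[C@H]1CC(O[Li])=C[C@@H]2C | intermediate (not isolated)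
7 | (3aR,4S,7aS)-3a,4-dimethyl-6-[(triisopropylsilyl)oxy]-2,3,3a,4,7,7a-hexahydro-1H-inden-1-one | C[C@]12CCC(=O)[C@H]1CC(O[Si](C(C)C)(C(C)C)C(C)C)=C[C@@H]2C | intermediate
8 | prop-2-yn-1-ol | C#CCO | starting material
9 | bromomagnesium (Z)-3-(bromomagnesio)-2-methylprop-2-en-1-olate | Br[Mg]OC/C(C)=C\[Mg]Br | intermediate (not isolated)
10 | (Z)-3-iodo-2-methylprop-2-en-1-ol | OC/C(C)=C\I | intermediate
11 | (Z)-tert-butyl[(3-iodo-2-methylprop-2-en-1-yl)oxy]dimethylsilane | CC(C)(C)[Si](C)(C)OC/C(C)=C\I | intermediate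
12 | (3aR,4S,7aS)-2-[(1Z)-3-(TBS-oxy)-2-methylprop-1-enyl]-3a,4-dimethyl-6-(TIPS-oxy)-2,3,3a,4,7,7a-hexahydro-1H-inden-1-one (C2 mixture) | C[C@]12CC(/C=C(/C)CO[Si](C)(C)C(C)(C)C)C(=O)[C@H]1CC(O[Si](C(C)C)(C(C)C)C(C)C)=C[C@@H]2C | intermediate
13 | potassium dienolate of 12 | C[C@]12CC(/C=C(/C)CO[Si](C)(C)C(C)(C)C)=C(O[K])[C@H]1CC(O[Si](C(C)C)(C(C)C)C(C)C)=C[C@@H]2C | intermediate (not isolated)
14 | (2R,3aR,4S,7aS)-2-hydroxy-2-[(1Z)-3-(TBS-oxy)-2-methylprop-1-enyl]-3a,4-dimethyl-6-(TIPS-oxy)-2,3,3a,4,7,7a-hexahydro-1H-inden-1-one | C[C@]12C[C@@](O)(/C=C(/C)CO[Si](C)(C)C(C)(C)C)C(=O)[C@H]1CC(O[Si](C(C)C)(C(C)C)C(C)C)=C[C@@H]2C | intermediate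
15 | (1S,2R,3aR,4S,7aS)-2-[(1Z)-3-(TBS-oxy)-2-methylprop-1-enyl]-3a,4-dimethyl-6-(TIPS-oxy)-2,3,3a,4,7,7a-hexahydro-1H-indene-1,2-diol | C[C@]12C[C@@](O)(/C=C(/C)CO[Si](C)(C)C(C)(C)C)[C@@H](O)[C@H]1CC(O[Si](C(C)C)(C(C)C)C(C)C)=C[C@@H]2C | intermediate
16 | (2E)-3-methylpent-2-enoic acid | CC/C(C)=C/C(=O)O | starting material
17 | C1 (2E)-3-methylpent-2-enoate of diol 15 | C[C@]12C[C@@](O)(/C=C(/C)CO[Si](C)(C)C(C)(C)C)[C@@H](OC(=O)/C=C(C)/CC)[C@H]1CC(O[Si](C(C)C)(C(C)C)C(C)C)=C[C@@H]2C | intermediate
18 | (1S,2R,3aR,4S,7aS)-2-hydroxy-2-[(1Z)-3-hydroxy-2-methylprop-1-enyl]-3a,4-dimethyl-6-oxooctahydro-1H-inden-1-yl (2E)-3-methylpent-2-enoate | C[C@]12C[C@@](O)(/C=C(/C)CO)[C@@H](OC(=O)/C=C(C)/CC)[C@H]1CC(=O)C[C@@H]2C | intermediate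
19 | (1S,2S,3aR,4S,7aS)-2-hydroxy-2-[(2R,3S)-3-(hydroxymethyl)-3-methyloxiran-2-yl]-3a,4-dimethyl-6-oxooctahydro-1H-inden-1-yl (2E)-3-methylpent-2-enoate | C[C@]12C[C@@](O)([C@H]3O[C@@]3(C)CO)[C@@H](OC(=O)/C=C(C)/CC)[C@H]1CC(=O)C[C@@H]2C | intermediate (not isolated)
20 | primary tosylate of 19 | C[C@]12C[C@@](O)([C@H]3O[C@@]3(C)COS(=O)(=O)c3ccc(C)cc3)[C@@H](OC(=O)/C=C(C)/CC)[C@H]1CC(=O)C[C@@H]2C | intermediate
21 | (1S,3R,4aR,5S,8aS)-3-[(2R)-2-hydroxy-1-(tosyloxy)propan-2-yl]-4a,5-dimethyl-2,7-dioxodecahydronaphthalen-1-yl (2E)-3-methylpent-2-enoate | CC/C(C)=C/C(=O)O[C@@H]1C(=O)[C@@H]([C@@](C)(O)COS(=O)(=O)c3ccc(C)cc3)C[C@@]2(C)[C@@H]1CC(=O)C[C@@H]2C | intermediate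
22 | (1S,2R,3S,4aR,5S,8aS)-2-hydroxy-3-[(2R)-2-hydroxy-1-(tosyloxy)propan-2-yl]-4a,5-dimethyl-7-oxodecahydronaphthalen-1-yl (2E)-3-methylpent-2-enoate | CC/C(C)=C/C(=O)O[C@@H]1[C@H](O)[C@@H]([C@@](C)(O)COS(=O)(=O)c3ccc(C)cc3)C[C@@]2(C)[C@@H]1CC(=O)C[C@@H]2C | intermediate
23 | (1S,2R,3S,4aR,5S,8aS)-2-hydroxy-4a,5-dimethyl-3-[(2R)-2-methyloxiran-2-yl]-7-oxodecahydronaphthalen-1-yl (2E)-3-methylpent-2-enoate | CC/C(C)=C/C(=O)O[C@@H]1[C@H](O)[C@@H]([C@]2(C)CO2)C[C@@]2(C)[C@@H]1CC(=O)C[C@@H]2C | target

**Totals and risks**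

Total step count: 15. Longest linear sequence: 13 (steps 1–4 and 7–15).

Step 13 (key ring expansion). The activated oxirane may be opened by the neighbouring enoate carbonyl instead of by the migrating bond, the ester-bearing ring carbon may migrate, or the tertiary oxirane carbon may ionise. The fallback runs the rearrangement before the ester is introduced. It sets out from diol 15: silylation of the secondary hydroxyl (TBSOTf, 2,6-lutidine) would give the bis-TBS TIPS-enol ether F1. Buffered HF·pyridine would remove the primary TBS and the enol silyl group to give the ene-diol ketone with a C1 silyl ether F2. The epoxidation and in situ tosylation of step 12 would give the silyloxy epoxy tosylate F3. Lewis-acid semipinacol rearrangement of this non-participating silyl ether would give the ring-expanded silyloxy ketone F4. HF·pyridine would free the α-hydroxy ketone F5, and Steglich esterification with 16 comes back to the route at 21.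

Step 7 (enolate alkenylation). The coupling may stall on the hindered ketone, alkenylate twice, or let the β,γ-double bond drift into conjugation with loss of the Z geometry. The fallback reverses the polarity and sets out from 7: bromination of its lithium enolate with NBS would give the 2-bromo ketone F6. Iodide 11 would be turned into the (Z)-alkenylzinc chloride F7 (t-BuLi, then ZnCl2). A nickel-catalysed Negishi coupling of the α-bromo ketone with this alkenylzinc reagent comes back at 12.

Step 12 (asymmetric epoxidation). The titanium–tartrate epoxidation may turn over very slowly and with eroded face control, because the Z-alkene carries a fully substituted carbinol cis to the hydroxymethyl group. The fallback uses the tertiary allylic hydroxyl as the directing group before desilylation. It sets out from ester 17: VO(acac)2/TBHP would give the silyl-protected epoxide F8, with the face fixed by allylic 1,3-strain. TBAF/AcOH would then give epoxy alcohol 19, now isolated, and tosylation comes back at 20.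

Further compounds

F1 | step 13 | C1 TBS ether of diol 15 (C12 TBS ether and TIPS enol ether retained) | C[C@]12C[C@@](O)(/C=C(/C)CO[Si](C)(C)C(C)(C)C)[C@@H](O[Si](C)(C)C(C)(C)C)[C@H]1CC(O[Si](C(C)C)(C(C)C)C(C)C)=C[C@@H]2C
F2 | step 13 | ene-diol ketone with C1 TBS ether | C[C@]12C[C@@](O)(/C=C(/C)CO)[C@@H](O[Si](C)(C)C(C)(C)C)[C@H]1CC(=O)C[C@@H]2C
F3 | step 13 | epoxy tosylate with C1 TBS ether | C[C@]12C[C@@](O)([C@H]3O[C@@]3(C)COS(=O)(=O)c3ccc(C)cc3)[C@@H](O[Si](C)(C)C(C)(C)C)[C@H]1CC(=O)C[C@@H]2C
F4 | step 13 | ring-expanded β-hydroxy ketone with C1 TBS ether | CC(C)(C)[Si](C)(C)O[C@@H]1C(=O)[C@@H]([C@@](C)(O)COS(=O)(=O)c3ccc(C)cc3)C[C@@]2(C)[C@@H]1CC(=O)C[C@@H]2C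
F5 | step 13 | ring-expanded α-hydroxy ketone (free C1 hydroxyl) | O[C@@H]1C(=O)[C@@H]([C@@](C)(O)COS(=O)(=O)c3ccc(C)cc3)C[C@@]2(C)[C@@H]1CC(=O)C[C@@H]2C
F6 | step 7 | 2-bromo derivative of ketone 7 (C2 mixture) | C[C@]12CC(Br)C(=O)[C@H]1CC(O[Si](C(C)C)(C(C)C)C(C)C)=C[C@@H]2C
F7 | step 7 | (Z)-[3-(TBS-oxy)-2-methylprop-1-enyl]zinc chloride | CC(C)(C)[Si](C)(C)OC/C(C)=C\[Zn]Cl
F8 | step 12 | (2R,3S)-epoxide of 17 (C12 TBS ether and TIPS enol ether retained) | C[C@]12C[C@@](O)([C@H]3O[C@@]3(C)CO[Si](C)(C)C(C)(C)C)[C@@H](OC(=O)/C=C(C)/CC)[C@H]1CC(O[Si](C(C)C)(C(C)C)C(C)C)=C[C@@H]2C
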